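Try to keep the rate proportional to partner, and the east and south-west runs refuse it.

| flask | substrate | partner | free catalyst | time |
|---|---|---|---|---|
| east | 50.0 mM | 100 mM | 0.100 mM |  |
| south-west | 20.0 mM | 70.0 mM | 0.100 mM |  |
| west | 50.0 mM | 100 mM | 0.150 mM |  |
| north | 75.0 mM | 100 mM | 0.100 mM |  |
| north-east | 100 mM | 100 mM | 0.100 mM | 75 min |

| run | time / min | [product] / mM |
|---|---|---|
| east run | 9.4 | 6.37 |
| east run | 19 | 12.29 |
| east run | 28 | 16.50 |
| east run | 38 | 20.91 |
| east run | 47 | 24.28 |
| east run | 56 | 26.70 |
| east run | 66 | 29.79 |
| east run | 75 | 31.58 |
| south-west run | 9.4 | 2.22 |
| south-west run | 19 | 3.92 |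
| south-west run | 28 | 5.64 |
| south-west run | 38 | 7.12 |
| south-west run | 47 | 8.22 |
| south-west run | 56 | 9.57 |
| south-west run | 66 | 10.41 |
| south-west run | 75 | 11.62 |
| west run | 9.4 | 10.06 |
| west run | 19 | 17.85 |
| west run | 28 | 23.44 |
| west run | 38 | 28.16 |
| west run | 47 | 31.63 |
| west run | 56 | 34.24 |
| west run | 66 | 37.29 |
| west run | 75 | 39.03 |
| north run | 9.4 | 9.97 |
| north run | 19 | 18.29 |
| north run | 28 | 24.61 |
| north run | 38 | 30.81 |
| north run | 47 | 34.61 |
| north run | 56 | 38.89 |
| north run | 66 | 42.46 |
| north run | 75 | 45.70 |

(standard deviation of a reading: 0.2 mM)

- Overall: substrate + partner -> product, with free catalyst as catalyst.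
- Constant volume, constant temperature.
- A reading of a species includes what of it is bound.
- An order is taken over about fifteen percent of the charge, up and down.

1. order of the initial rate in [substrate], near the charge of the east run, the rate being that where two percent of its substrate are product (one fixed amount of product, the same in the runs compared)
2. order of the initial rate in [partner], near the charge of the east run, the rate being that where two percent of its substrate are product
3. the south-west run starts with 30.0 mM less of substrate and of partner than the east run, and with no product. Compared where both hold the same amount of substrate, once fifteen percent of what the south-west run was charged with has turned into product, is the south-west run faster, slower or alike (within a tenth)?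
4. product in the north-east run at 75 min, as a share of the substrate charged

1. Take substrate as first order: the north run over the east run at the second reading gives an order of 0.981. So write k = ln(S₀/S)/t, with S substrate and S₀ its charge: k is a first-order coefficient averaged from the start up to time t, and it changes with t as partner falls. At the fourth reading, the east run gives kE = 0.0143 min⁻¹ and the south-west run kW = 0.0116 min⁻¹. Mean partner over that span is RE = 89.5 mM and RW = 66.4 mM.

2. Turn the question round: for a partner order of one, kE/kW would have to equal RE/RW, which is 1.35. The reading is 1.23, smaller.

3. So define the partner order n = ln(kE/kW)/ln(RE/RW), the power of partner that the rate follows: it reads 0.696. The scatter of the south-west reading alone gives about 0.118, so order one stands 2.58 such widths away.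

4. The south-west charge holds the substrate and partner of the east run after 30.0 mM has turned, but without its product. The south-west run makes 0.206 mM min⁻¹ up to its second reading, and the east run 0.199 mM min⁻¹ between its last two, near the same substrate. I say alike.

5. In the north-east run substrate and partner start equal and fall together. Scale kE to full partner: kA = 0.0154 min⁻¹. The fraction x of substrate left then obeys x^(−n) = one + n·kA·t, which gives my share of 57.1 %.

6. The forecast gives 1.05, 0.5, alike and 58 %. In its words: “This gives a partner order near 0.5”.

7. The flask gives 1.0, 0.68, alike and 57.5 %. The forecast's partner order is lower; its other three answers stand.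

    free catalyst + substrate + partner → product + free catalyst (3600 L² mol⁻² min⁻¹)
    free catalyst + impurity → spent catalyst
    2 partner ⇌ idle reagent dimer, settled at all times (9.120 L mol⁻¹)

Take away the pairing of partner to idle reagent dimer and the partner order goes from 0.68 to 1.0. Let the pairing keep pace, and call u the partner paired over the partner free: the order is then (one + u)/(one + u + u). The read 0.696 gives u = 0.776, so 43.7 % of the partner counted over the east and south-west spans sits paired. Without that pairing the north-east run reaches 69.5 % of product, against 57.5 %.

(The readings are simulated for substances that don't exist, and the scatter is random.)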